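**Plan**

- Retrosynthesis: the four MOM ethers are removed last. Ring C (flavanone numbering O1, C2, C3, C4=O, C4a, C5–C8, C8a) is then cut at O1–C2 and at C3–C4 in one stroke. Each prenyl group is traced back to an O→C or Br→C transfer on a commercial hydroxybenzaldehyde.
- Enabling feature: in ring C the unit O1–C8a=C4a–C4(=O) is a salicyloyl group, a latent 1,4-dipole (phenolic O1, acyl C4). C2–C3 is the vinyl group of a vinylarene whose C2 is benzylic to the electron-rich ring B. Ring C is therefore a formal [4+2] of a salicylic acid ketal and a styrene.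
- Forward, ring A: five steps from 2,4,6-trihydroxybenzaldehyde give ketal 8. An aromatic Claisen rearrangement starting from the future O1 fixes the 8-prenyl/O1 relationship without ambiguity.
- Forward, ring B: three steps from 3-bromo-4,5-dihydroxybenzaldehyde give styrene 13. A nickel-catalysed annulation of 8 with 13 (loss of acetone) closes ring C, and deprotection gives the target.
- Stereochemistry: the single stereocentre (C2, S) is set in the annulation by the chiral ligand on nickel. Only an acidic deprotection follows, which cannot open the flavanone.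

Key step: step 9

Remark: the sense of induction of the ligand in step 9 cannot be predicted with confidence; t-BuPHOX is used as the enantiomer that a test run shows to give the 2S product.
Remark: tert-butyl 2-methylbut-3-en-2-yl carbonate is treated as a purchasable reagent (otherwise it is one operation from 2-methylbut-3-en-2-ol and Boc2O).

**Route**

Step 1
Reactants: 1 2,4,6-trihydroxybenzaldehyde
Product: 2 2-hydroxy-4,6-bis(methoxymethoxy)benzaldehyde
Conditions: MOMCl (2.1 equiv), i-Pr2NEt (2.5 equiv), CH2Cl2, 0 °C to rt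
Reagents that add atoms: chloromethyl methyl ether (MOMCl), COCCl
Why: O-alkylation (MOM acetal formation) should take the para hydroxyl and one of the two equivalent ortho hydroxyls, while the remaining ortho hydroxyl, hydrogen-bonded to the aldehyde, is the least nucleophilic and should stay free.

Step 2
Reactants: 2 2-hydroxy-4,6-bis(methoxymethoxy)benzaldehyde
Product: 3 2,4-bis(methoxymethoxy)-6-[(2-methylbut-3-en-2-yl)oxy]benzaldehyde
Conditions: tert-butyl 2-methylbut-3-en-2-yl carbonate (1.3 equiv), Pd(PPh3)4 (3 mol %), THF, 0 °C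
Reagents that add atoms: tert-butyl 2-methylbut-3-en-2-yl carbonate, C=CC(C)(C)OC(=O)OC(C)(C)C
Why: In this decarboxylative Tsuji–Trost O-allylation the 1,1-dimethylallyl palladium cation (formed with loss of CO2 and tert-butoxide) should be captured by the phenoxide at its more substituted end under kinetic control at low temperature, giving the tertiary aryl ether needed for step 3.

Step 3
Reactants: 3 2,4-bis(methoxymethoxy)-6-[(2-methylbut-3-en-2-yl)oxy]benzaldehyde
Product: 5 2-hydroxy-4,6-bis(methoxymethoxy)-3-(3-methylbut-2-en-1-yl)benzaldehyde, via ortho-dienone 4 (not isolated)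
Conditions: toluene, 110 °C, sealed tube
Reagents that add atoms: none
Why: The aromatic Claisen rearrangement ([3,3]) should move the allyl unit, with exchange of its ends, from oxygen to the only free ortho carbon, so that the 1,1-dimethylallyl ether becomes a linear prenyl group and the freed hydroxyl is necessarily the one next to it; tautomerisation of dienone 4 restores the arene.

Step 4
Reactants: 5 2-hydroxy-4,6-bis(methoxymethoxy)-3-(3-methylbut-2-en-1-yl)benzaldehyde
Product: 6 2-hydroxy-4,6-bis(methoxymethoxy)-3-(3-methylbut-2-en-1-yl)benzoic acid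
Conditions: NaClO2 (3 equiv), NaH2PO4 (4 equiv), 2-methyl-2-butene (30 equiv), t-BuOH/H2O, 0 °C to rt
Reagents that add atoms: sodium chlorite, [Na+].[O-]Cl=O
Why: The Pinnick oxidation should convert the aldehyde to the acid at pH 3–4, which the MOM ethers tolerate, and the large excess of 2-methyl-2-butene should intercept hypochlorous acid before it reaches the prenyl alkene or the electron-rich ring.

Step 5
Reactants: 6 2-hydroxy-4,6-bis(methoxymethoxy)-3-(3-methylbut-2-en-1-yl)benzoic acid
Product: 8 5,7-bis(methoxymethoxy)-2,2-dimethyl-8-(3-methylbut-2-en-1-yl)-4H-1,3-benzodioxin-4-one, via 2-methoxypropan-2-yl ester 7 (not isolated)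
Conditions: 2-methoxypropene (5 equiv), PPTS (10 mol %), 4 Å MS, CH2Cl2, 0 °C to rt
Reagents that add atoms: 2-methoxypropene, C=C(C)OC
Why: Addition of the carboxylic acid to the enol ether, followed by intramolecular ketal exchange with the ortho hydroxyl (loss of methanol), is the enol-ether form of the classical cyclic acylal formation from salicylic acids and enol esters, and it avoids the strong acids (TFA/TFAA, SOCl2) that would cleave the MOM ethers or cyclise the prenyl group onto oxygen.

Step 6
Reactants: 9 3-bromo-4,5-dihydroxybenzaldehyde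
Product: 10 3-bromo-4,5-bis(methoxymethoxy)benzaldehyde
Conditions: MOMCl (2.5 equiv), i-Pr2NEt (3 equiv), CH2Cl2, 0 °C to rt
Reagents that add atoms: chloromethyl methyl ether (MOMCl), COCCl
Why: Double O-alkylation of the catechol gives MOM ethers, which should survive ylide, organolithium and zerovalent nickel chemistry and later stabilise the ortho-lithio species.

Step 7
Reactants: 10 3-bromo-4,5-bis(methoxymethoxy)benzaldehyde
Product: 11 1-bromo-5-ethenyl-2,3-bis(methoxymethoxy)benzene
Conditions: Ph3PCH3Br (1.3 equiv), KOt-Bu (1.25 equiv), THF, 0 °C to rt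
Reagents that add atoms: methyltriphenylphosphonium bromide, C[P+](c1ccccc1)(c1ccccc1)c1ccccc1.[Br-]
Why: Wittig methylenation of the aromatic aldehyde with the non-stabilised ylide should give the terminal vinyl group without touching the aryl bromide or the acetal ethers.

Step 8
Reactants: 11 1-bromo-5-ethenyl-2,3-bis(methoxymethoxy)benzene
Product: 13 5-ethenyl-1,2-bis(methoxymethoxy)-3-(3-methylbut-2-en-1-yl)benzene, via aryllithium 12 (not isolated)
Conditions: n-BuLi (1.05 equiv), THF, −78 °C; then CuBr·SMe2 (10 mol %), prenyl bromide (1.3 equiv), −78 to 0 °C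
Reagents that add atoms: 1-bromo-3-methylbut-2-ene (prenyl bromide), CC(C)=CCBr
Why: Bromine–lithium exchange at −78 °C should be much faster than addition of the alkyllithium to the styrene, aryllithium 12 is stabilised by the neighbouring MOM oxygen, and copper-catalysed allylic substitution at the unhindered CH2 end of prenyl bromide (SN2) should give the linear prenyl arene.

Step 9
Reactants: 8 5,7-bis(methoxymethoxy)-2,2-dimethyl-8-(3-methylbut-2-en-1-yl)-4H-1,3-benzodioxin-4-one; 13 5-ethenyl-1,2-bis(methoxymethoxy)-3-(3-methylbut-2-en-1-yl)benzene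
Product: 16 (2S)-2-[3,4-bis(methoxymethoxy)-5-(3-methylbut-2-en-1-yl)phenyl]-5,7-bis(methoxymethoxy)-8-(3-methylbut-2-en-1-yl)-2,3-dihydro-4H-chromen-4-one, via acylnickel aryloxide 14 (not isolated), via benzylnickel aryloxide 15 (not isolated)
Conditions: 13 (1.5 equiv), Ni(cod)2 (10 mol %), t-BuPHOX (12 mol %, the antipode that furnishes the 2S product), toluene, 80 °C, argon
Reagents that add atoms: none
Why: Proposed new method: zerovalent nickel should insert into the acyl–oxygen bond of ketal ester 8 and expel acetone by β-aryloxide elimination to give the five-membered nickelacycle 14; this should take up the vinyl group of 13 by 2,1-migratory insertion into the nickel–acyl bond (new C3–C4 bond, nickel on the benzylic carbon as an η3-benzyl unit) to give 15, and carbon–oxygen reductive elimination should then form O1–C2 and return zerovalent nickel. The closest known reaction type is the nickel-catalysed annulation of salicylic acid ketals with alkynes, which gives chromones with loss of the ketone, together with related nickel-catalysed decarbonylative and decarboxylative annulations of cyclic anhydrides and isatoic anhydrides with allenes, for which chiral P,N ligands are reported to give enantioenriched products; the step extends the alkyne case to a vinylarene. Ring C closes as a formal [4+2] (O1–C8a–C4a–C4 from the salicylate, C2–C3 from the alkene), the last bond by ring-contracting reductive elimination from the seven-membered nickelacycle 15. The C2 stereocentre is controlled by the chiral ligand on nickel, either in the face-selective insertion or, if the η3-benzyl unit equilibrates, in the reductive elimination, which is expected to proceed with retention at carbon. The step needs regioselectivity (acyl to the CH2 end, secured by η3-benzyl stabilisation on the electron-rich arene), chemoselectivity for the monosubstituted vinyl group over the two trisubstituted prenyl alkenes (which should not insert), and suppression of β-hydride elimination to the chalcone (secured by the metallacycle and by η3-benzyl binding, with the hemilabile oxazoline arm opening a site only for alkene uptake). At 80 °C ketal 8 should not fragment to a free quinoketene, so no racemic background cycloaddition is expected.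

Step 10
Reactants: 16 (2S)-2-[3,4-bis(methoxymethoxy)-5-(3-methylbut-2-en-1-yl)phenyl]-5,7-bis(methoxymethoxy)-8-(3-methylbut-2-en-1-yl)-2,3-dihydro-4H-chromen-4-one
Product: 17 (2S)-2-[3,4-dihydroxy-5-(3-methylbut-2-en-1-yl)phenyl]-5,7-dihydroxy-8-(3-methylbut-2-en-1-yl)-2,3-dihydro-4H-chromen-4-one
Conditions: 3 M aq. HCl/MeOH (1:5), 45 °C
Reagents that add atoms: none
Why: Acid-catalysed acetal exchange with methanol should remove the four MOM groups as dimethoxymethane; acid, unlike base, cannot open the flavanone by retro-oxa-Michael reaction, so C2 should keep its configuration, and the mild temperature and short time are meant to outrun cyclisation of the prenyl groups onto the neighbouring hydroxyls.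

**Compound list**

1 | 2,4,6-trihydroxybenzaldehyde | O=Cc1c(O)cc(O)cc1O | starting material
2 | 2-hydroxy-4,6-bis(methoxymethoxy)benzaldehyde | O=Cc1c(O)cc(OCOC)cc1OCOC | intermediate
3 | 2,4-bis(methoxymethoxy)-6-[(2-methylbut-3-en-2-yl)oxy]benzaldehyde | O=Cc1c(OC(C)(C)C=C)cc(OCOC)cc1OCOC | intermediate
4 | 2,4-bis(methoxymethoxy)-5-(3-methylbut-2-en-1-yl)-6-oxocyclohexa-1,3-diene-1-carbaldehyde (ortho-dienone, racemic) | O=CC1=C(OCOC)C=C(OCOC)C(CC=C(C)C)C1=O | intermediate (not isolated)
5 | 2-hydroxy-4,6-bis(methoxymethoxy)-3-(3-methylbut-2-en-1-yl)benzaldehyde | O=Cc1c(O)c(CC=C(C)C)c(OCOC)cc1OCOC | intermediate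
6 | 2-hydroxy-4,6-bis(methoxymethoxy)-3-(3-methylbut-2-en-1-yl)benzoic acid | OC(=O)c1c(O)c(CC=C(C)C)c(OCOC)cc1OCOC | intermediate
7 | 2-methoxypropan-2-yl 2-hydroxy-4,6-bis(methoxymethoxy)-3-(3-methylbut-2-en-1-yl)benzoate | COC(C)(C)OC(=O)c1c(O)c(CC=C(C)C)c(OCOC)cc1OCOC | intermediate (not isolated)
8 | 5,7-bis(methoxymethoxy)-2,2-dimethyl-8-(3-methylbut-2-en-1-yl)-4H-1,3-benzodioxin-4-one | CC1(C)OC(=O)c2c(OCOC)cc(OCOC)c(CC=C(C)C)c2O1 | intermediate
9 | 3-bromo-4,5-dihydroxybenzaldehyde | O=Cc1cc(O)c(O)c(Br)c1 | starting material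
10 | 3-bromo-4,5-bis(methoxymethoxy)benzaldehyde | O=Cc1cc(OCOC)c(OCOC)c(Br)c1 | intermediate
11 | 1-bromo-5-ethenyl-2,3-bis(methoxymethoxy)benzene | C=Cc1cc(OCOC)c(OCOC)c(Br)c1 | intermediate
12 | [5-ethenyl-2,3-bis(methoxymethoxy)phenyl]lithium | C=Cc1cc(OCOC)c(OCOC)c([Li])c1 | intermediate (not isolated)
13 | 5-ethenyl-1,2-bis(methoxymethoxy)-3-(3-methylbut-2-en-1-yl)benzene | C=Cc1cc(OCOC)c(OCOC)c(CC=C(C)C)c1 | intermediate
14 | five-membered nickelacycle Ni–C(=O)–C4a–C8a–O (acylnickel aryloxide of the ring A salicyloyl unit; ligand on nickel omitted) | O=C1[Ni]Oc2c(CC=C(C)C)c(OCOC)cc(OCOC)c12 | intermediate (not isolated)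
15 | seven-membered nickelacycle Ni–CH(aryl)–CH2–C(=O)–C4a–C8a–O (benzylnickel aryloxide; configuration at the benzylic carbon as in 16; ligand on nickel omitted) | O=C1C[C@@H](c3cc(OCOC)c(OCOC)c(CC=C(C)C)c3)[Ni]Oc2c(CC=C(C)C)c(OCOC)cc(OCOC)c12 | intermediate (not isolated)
16 | (2S)-2-[3,4-bis(methoxymethoxy)-5-(3-methylbut-2-en-1-yl)phenyl]-5,7-bis(methoxymethoxy)-8-(3-methylbut-2-en-1-yl)-2,3-dihydro-4H-chromen-4-one | CC(C)=CCc1cc([C@@H]2CC(=O)c3c(OCOC)cc(OCOC)c(CC=C(C)C)c3O2)cc(OCOC)c1OCOC | intermediate
17 | (2S)-2-[3,4-dihydroxy-5-(3-methylbut-2-en-1-yl)phenyl]-5,7-dihydroxy-8-(3-methylbut-2-en-1-yl)-2,3-dihydro-4H-chromen-4-one | CC(C)=CCc1cc([C@@H]2CC(=O)c3c(O)cc(O)c(CC=C(C)C)c3O2)cc(O)c1O | target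

Total step count: 10. Longest linear sequence: 7 (steps 1–5, 9, 10).

**Steps most likely to fail**

1. Step 9 (proposed new method). Oxidative addition may be slow at the acyl–oxygen bond, which is flanked by two ortho substituents on an electron-rich ring. β-Hydride elimination from the benzylnickel stage may open the system to a chalcone that recloses without stereocontrol. Facial selectivity may be poor. The fallback uses known chemistry, sets out from 8 and 10 and returns at 16:
   - Ketal 8 is opened with the lithium enolate of allyl acetate (LiN(i-Pr)2, THF, −78 °C, acetic acid quench; acetone is lost) to allyl 3-[2-hydroxy-4,6-bis(methoxymethoxy)-3-(3-methylbut-2-en-1-yl)phenyl]-3-oxopropanoate F1.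
   - Bromide 10 is prenylated by Stille coupling (tributyl(3-methylbut-2-en-1-yl)stannane, Pd(PPh3)4, DMF, 90 °C) to 3,4-bis(methoxymethoxy)-5-(3-methylbut-2-en-1-yl)benzaldehyde F2.
   - Knoevenagel condensation of F1 with F2 (piperidine, AcOH, 4 Å MS, toluene) should give allyl 3-[3,4-bis(methoxymethoxy)-5-(3-methylbut-2-en-1-yl)phenyl]-2-[2-hydroxy-4,6-bis(methoxymethoxy)-3-(3-methylbut-2-en-1-yl)benzoyl]prop-2-enoate F3.
   - A cinchona-alkaloid-derived thiourea (10 mol %, toluene, −25 °C; the quinine- or quinidine-derived pseudo-enantiomer chosen for the 2S sense) should catalyse the enantioselective intramolecular oxa-Michael addition of the single free phenol. This gives allyl (2S)-2-[3,4-bis(methoxymethoxy)-5-(3-methylbut-2-en-1-yl)phenyl]-5,7-bis(methoxymethoxy)-8-(3-methylbut-2-en-1-yl)-4-oxo-3,4-dihydro-2H-chromene-3-carboxylate F4.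
   - Pd(PPh3)4 with morpholine (THF, rt) removes the allyl group, and the β-keto acid loses CO2 to give 16.

2. Step 5. Ring closure may stall at the open ester, or the activated cyclic ester may be opened by the liberated methanol to the methyl ester. The fallback sets out from 6 and returns at 16. Acid 6 is treated with dimethyl acetylenedicarboxylate, CuI and NaHCO3 (MeCN, 80 °C); conjugate addition of the carboxylate and then of the phenol to the same alkyne carbon, under basic conditions, should give methyl 2-(2-methoxy-2-oxoethyl)-5,7-bis(methoxymethoxy)-8-(3-methylbut-2-en-1-yl)-4-oxo-4H-1,3-benzodioxine-2-carboxylate F5. F5 is a ketal of a keto diester and takes the place of 8 in step 9, where the keto diester is expelled instead of acetone.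

3. Step 10. Acid-catalysed cyclisation of a prenyl group onto the neighbouring free hydroxyl (chroman formation) may compete with the slower MOM cleavages. The fallback sets out from 16 and returns at 17. TMSOTf with 2,2'-bipyridyl (CH2Cl2, 0 °C to rt) should exchange the aryl MOM ethers for silyl ethers under aprotic, buffered conditions, giving (2S)-2-[3,4-bis(trimethylsilyloxy)-5-(3-methylbut-2-en-1-yl)phenyl]-8-(3-methylbut-2-en-1-yl)-5,7-bis(trimethylsilyloxy)-2,3-dihydro-4H-chromen-4-one F6. Hydrolysis with water at rt then gives 17.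

**Further compounds**

F1 | step 9 | allyl 3-[2-hydroxy-4,6-bis(methoxymethoxy)-3-(3-methylbut-2-en-1-yl)phenyl]-3-oxopropanoate | C=CCOC(=O)CC(=O)c1c(O)c(CC=C(C)C)c(OCOC)cc1OCOC
F2 | step 9 | 3,4-bis(methoxymethoxy)-5-(3-methylbut-2-en-1-yl)benzaldehyde | O=Cc1cc(OCOC)c(OCOC)c(CC=C(C)C)c1
F3 | step 9 | allyl 3-[3,4-bis(methoxymethoxy)-5-(3-methylbut-2-en-1-yl)phenyl]-2-[2-hydroxy-4,6-bis(methoxymethoxy)-3-(3-methylbut-2-en-1-yl)benzoyl]prop-2-enoate (mixture of alkene isomers) | C=CCOC(=O)C(=Cc1cc(OCOC)c(OCOC)c(CC=C(C)C)c1)C(=O)c1c(O)c(CC=C(C)C)c(OCOC)cc1OCOC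
F4 | step 9 | allyl (2S)-2-[3,4-bis(methoxymethoxy)-5-(3-methylbut-2-en-1-yl)phenyl]-5,7-bis(methoxymethoxy)-8-(3-methylbut-2-en-1-yl)-4-oxo-3,4-dihydro-2H-chromene-3-carboxylate (C3 epimers) | C=CCOC(=O)C1[C@@H](c2cc(OCOC)c(OCOC)c(CC=C(C)C)c2)Oc2c(CC=C(C)C)c(OCOC)cc(OCOC)c2C1=O
F5 | step 5 | methyl 2-(2-methoxy-2-oxoethyl)-5,7-bis(methoxymethoxy)-8-(3-methylbut-2-en-1-yl)-4-oxo-4H-1,3-benzodioxine-2-carboxylate (racemic) | COC(=O)CC1(C(=O)OC)OC(=O)c2c(OCOC)cc(OCOC)c(CC=C(C)C)c2O1
F6 | step 10 | (2S)-2-[3,4-bis(trimethylsilyloxy)-5-(3-methylbut-2-en-1-yl)phenyl]-8-(3-methylbut-2-en-1-yl)-5,7-bis(trimethylsilyloxy)-2,3-dihydro-4H-chromen-4-one | CC(C)=CCc1cc([C@@H]2CC(=O)c3c(O[Si](C)(C)C)cc(O[Si](C)(C)C)c(CC=C(C)C)c3O2)cc(O[Si](C)(C)C)c1O[Si](C)(C)C
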